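102 s was the number I started from: the mean stay of the electrophile in the summer run, a pseudo-first-order lifetime read from the readings. Electrophile, the limiting reagent, enters at a steady rate over 2.0 min.

in all of them: electrophile 0.010 M (fed, over 2.0 min)

| flask | nucleophile | remark | time |
|---|---|---|---|
| autumn | 0.023 M | run made earlier |  |
| noon | 0.031 M | run made earlier |  |
| summer | 0.040 M | run made earlier |  |
| gamma | 0.0200 M |  | 2.0 min |
| epsilon | 0.0450 M |  | 2.0 min |
| delta | 0.0300 M |  | 2.0 min |

- autumn (time / s: electrophile / %, product / %): 10.0: 8.5, 0.7; 30.0: 22.9, 2.4; 60.0: 41.5, 8.4; 80.0: 52.7, 13.3; 120: 73.4, 26.4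
- noon (time / s: electrophile / %, product / %): 10.0: 8.0, 0.6; 20.0: 15.4, 1.6; 30.0: 22.4, 3.1; 60.0: 38.7, 11.3; 120: 65.6, 34.0
- summer (time / s: electrophile / %, product / %): 25.0: 18.4, 2.7; 50.0: 32.0, 9.7; 80.0: 44.7, 22.3; 90.0: 48.5, 26.0; 120: 59.2, 40.1

(readings scatter by 0.3 percentage points)

- the analysis behind the earlier runs scatters by 0.3 percentage points, standard deviation
- a reading or a percentage of product counts all its forms, free or not
- percentages count the whole charge, also what has not yet gone in

I kept a ledger of the electrophile. Its first entry was what had gone in, which had to equal standing electrophile plus product. At the end these summed to 99.3% in summer and 99.8% in autumn, so I opened no third entry. The second entry was the rate of transfer: the area under the standing electrophile, divided by the final product, gave the stay. Autumn gave 181 s and noon 129 s, so the stay shortened as nucleophile rose. Their mean inverse with nucleophile, 0.245 M⁻¹ s⁻¹, was what I carried: the consumption constant, one over stay times nucleophile. Multiplied by nucleophile and dosing time it gives the dose number x, and a steady feed with first-order loss has reacted 1 − (1 − e^(−x))/x by the end.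

- part of the electrophile that has reacted at the end, gamma
- part of the electrophile that has reacted at the end, epsilon
- part of the electrophile that has reacted at the end, delta
- what raising the concentration of nucleophile from its lowest to its highest value here does to the part of the electrophile that has reacted (changes below 5 percentage points count as none) (it rises / no change / it falls)

I reckoned 24.4% for gamma, 33.5% for delta and 44.5% for epsilon, a rise of 20 percentage points. The forecast said 23.6%, 33% and 43.6%, and it rises, holding that “the end-point scaling holds across the range”. My figures stand above these.

The flasks gave 23.9%, 33.1% and 44.4%: it rises, by 21 points.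

    crystals ⇌ acid set free, rate k1*(cs1 - [acid set free]) while solid is left; crystals form when [acid set free] > cs1 (solubility = 3.80 mM, k = 0.976 s⁻¹)
    nucleophile + product ⇌ idle adduct, settled at all times (K = 531 M⁻¹)
    nucleophile + acid set free ⇌ protonated nucleophile, settled at all times (K = 13000 M⁻¹)
    electrophile + nucleophile → acid set free + product (k = 0.297 M⁻¹ s⁻¹)

In epsilon the step from electrophile and nucleophile ran through the dose, half its turnover done by 1.27 min, while free nucleophile fell to 71.0% of its charge, though making product cost 9.87% of that charge. The remainder stood as protonated nucleophile, 0.00443 M, and idle adduct, 0.00419 M. Delta's answer moves by 5 points at 0.0244 M and at 0.0362 M of nucleophile. For a neighbour of epsilon charged with 0.18 M of nucleophile, 0.245 M⁻¹ s⁻¹ gives a dose number of 5.29 and 81.2% reacted; that flask gave 82.5%.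

(The data are simulated from invented constants, noise included.)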